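Assumption: the SMILES is read as rings A/B/C 2R,3S,4S and rings D/E/F 2S,3R. The sense of induction of the ligand in step 9 is assigned by analogy, and its equally available antipode is used if the first run shows the opposite sense.

**Retrosynthetic overview**
1. The last step only removes five benzyl-type ethers from the fully assembled dimer.
2. Key disconnection: C4 (ring C)–C8 (ring D) together with C3–OH, back to a flav-3-ene 3,4-oxide and an 8-iodoflavan-3-ol. Both partners are electrophiles and are joined through a C4 benzylic radical (Ni/Ti reductive cross-electrophile coupling) that sets C4 trans to C3–O.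
3. Ring C and ring F are closed before the coupling. Each is made in one operation from a phenol and the same enal (ortho-hydroxyalkylation, then oxa-6π closure) as a racemic 2H-chromene.
4. Absolute configuration: ring C comes from a manganese-salen epoxidation run as a kinetic resolution, and ring F from a copper-catalysed borylation/oxidation run as a kinetic resolution. C8–I comes from regioselective iodination.
5. Carbon sources: 4-iodophenol (rings B, E), acrolein (C2–C4 of both units) and resorcinol (rings A, D). The third oxygen of ring D comes from C–H borylation/oxidation.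

**Route**

Step 1
Reactants: 1 4-iodophenol
Product: 2 1-(benzyloxy)-4-iodobenzene
Conditions: BnBr (1.05 equiv), K2CO3, acetone, reflux
Reagents that add atoms: benzyl bromide, BrCc1ccccc1
Why: Williamson ether synthesis; the phenoxide is alkylated on oxygen and the aryl iodide is untouched.

Step 2
Reactants: 2 1-(benzyloxy)-4-iodobenzene; 3 acrolein
Product: 4 (E)-3-[4-(benzyloxy)phenyl]prop-2-enal
Conditions: Pd(OAc)2 (2 mol %), Bu4NCl, NaHCO3, DMF, 50 °C
Reagents that add atoms: none
Why: Heck reaction under Jeffery phase-transfer conditions; syn insertion and syn β-hydride elimination give only the E enal, and the weak base keeps acrolein from polymerising.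

Step 3
Reactants: 5 resorcinol
Product: 6 3-(benzyloxy)phenol
Conditions: 5 (3 equiv), BnBr (1 equiv), K2CO3 (1 equiv), acetone, reflux
Reagents that add atoms: benzyl bromide, BrCc1ccccc1
Why: Williamson ether synthesis with resorcinol in excess, so that statistics favour the mono ether and surplus 5 is washed out with water.

Step 4
Reactants: 6 3-(benzyloxy)phenol; 4 (E)-3-[4-(benzyloxy)phenyl]prop-2-enal
Product: 8 rac-7-(benzyloxy)-2-[4-(benzyloxy)phenyl]-2H-chromene, via titanium tetrakis(3-benzyloxyphenoxide) 7 (not isolated)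
Conditions: Ti(OEt)4 (0.25 equiv), toluene, reflux, EtOH distilled off; then 4, reflux
Reagents that add atoms: none
Why: Metal-phenoxide-directed ortho-hydroxyalkylation of the enal carbonyl (at the less hindered ortho carbon, para to OBn), loss of the former carbonyl oxygen to titanium and oxa-6π electrocyclisation close ring C; C2 is formed racemic and is resolved in step 5.

Step 5
Reactants: 8 rac-7-(benzyloxy)-2-[4-(benzyloxy)phenyl]-2H-chromene
Product: 9 (2R,3S,4S)-7-(benzyloxy)-2-[4-(benzyloxy)phenyl]-3,4-epoxychromane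
Conditions: (S,S)-[N,N'-bis(3,5-di-tert-butylsalicylidene)cyclohexane-1,2-diaminato]manganese chloride (5 mol %), NMO (5 equiv), mCPBA (0.45 equiv), CH2Cl2, −78 °C; cold aq NaOH wash; used crude, cold, the same day
Reagents that add atoms: mCPBA, OOC(=O)c1cccc(Cl)c1
Why: Jacobsen–Katsuki epoxidation run as a kinetic resolution; the (S,S) catalyst delivers oxygen to the 3S,4S face of chromenes, which lies anti to the 2-aryl group only in (S)-8, so this antipode reacts much faster and gives the epoxide trans to the aryl group (fixing C2 and C3 of ring C) while (R)-8 stays behind and is inert in step 11.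

Step 6
Reactants: 5 resorcinol
Product: 10 1,3-bis[(4-methoxybenzyl)oxy]benzene
Conditions: PMBCl (2.2 equiv), K2CO3, Bu4NI (cat.), DMF, 60 °C
Reagents that add atoms: 4-methoxybenzyl chloride, COc1ccc(CCl)cc1
Why: Double Williamson ether synthesis; PMB is chosen because every C–H bond of its ring has an ortho neighbour (needed in step 7) and it still falls in the final hydrogenolysis.

Step 7
Reactants: 10 1,3-bis[(4-methoxybenzyl)oxy]benzene
Product: 12 3,5-bis[(4-methoxybenzyl)oxy]phenol, via aryl pinacol boronate 11 (not isolated)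
Conditions: [Ir(OMe)(cod)]2 (1 mol %), dtbpy (2 mol %), B2pin2 (0.6 equiv), THF, 60 °C; then H2O2, aq NaOH, 0 °C
Reagents that add atoms: bis(pinacolato)diboron, CC1(C)OB(OC1(C)C)B1OC(C)(C)C(C)(C)O1 (its atoms stay only in 11); hydrogen peroxide, OO
Why: Sterically governed iridium-catalysed C–H borylation takes the only C–H bond without an ortho substituent (C5 of the resorcinol ring), and oxidation of the C–B bond then gives the phloroglucinol pattern of ring D.

Step 8
Reactants: 12 3,5-bis[(4-methoxybenzyl)oxy]phenol; 4 (E)-3-[4-(benzyloxy)phenyl]prop-2-enal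
Product: 14 rac-2-[4-(benzyloxy)phenyl]-5,7-bis[(4-methoxybenzyl)oxy]-2H-chromene, via titanium tetrakis(aryloxide) 13 (not isolated)
Conditions: Ti(OEt)4 (0.25 equiv), toluene, reflux, EtOH distilled off; then 4, reflux
Reagents that add atoms: none
Why: Same metal-phenoxide-directed ortho-hydroxyalkylation/oxa-6π sequence as in step 4; the two ortho positions of 12 are equivalent, the acid-free medium spares the PMB ethers, and ring F is formed racemic at C2 and resolved in step 9.

Step 9
Reactants: 14 rac-2-[4-(benzyloxy)phenyl]-5,7-bis[(4-methoxybenzyl)oxy]-2H-chromene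
Product: 16 (2S,3R)-2-[4-(benzyloxy)phenyl]-5,7-bis[(4-methoxybenzyl)oxy]chroman-3-ol, via trans-3-borylflavan 15 (not isolated)
Conditions: CuCl (5 mol %), (S,S)-Ph-BPE (6 mol %), KOtBu (10 mol %), B2pin2 (0.55 equiv), MeOH (2 equiv), THF, 0 °C; then H2O2, aq NaOH, 0 °C
Reagents that add atoms: bis(pinacolato)diboron, CC1(C)OB(OC1(C)C)B1OC(C)(C)C(C)(C)O1 (its atoms stay only in 15); hydrogen peroxide, OO
Why: Copper-catalysed enantioselective protoboration run as a kinetic resolution; the ligated Cu–Bpin adds syn across C3=C4 with boron at C3 and copper at benzylic C4, anti to the 2-aryl group, only (R)-14 offers that face to the chiral catalyst, and stereoretentive C–B oxidation gives the 2,3-trans (2S,3R) alcohol.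

Step 10
Reactants: 16 (2S,3R)-2-[4-(benzyloxy)phenyl]-5,7-bis[(4-methoxybenzyl)oxy]chroman-3-ol
Product: 17 (2S,3R)-2-[4-(benzyloxy)phenyl]-8-iodo-5,7-bis[(4-methoxybenzyl)oxy]chroman-3-ol
Conditions: NIS (1.0 equiv), CH2Cl2, −20 to 0 °C, dark
Reagents that add atoms: N-iodosuccinimide, O=C1CCC(=O)N1I
Why: Electrophilic aromatic iodination of the most electron-rich ring (D); C8, flanked by one free ether and the tied-back ring oxygen, reacts before C6, which sits between two free ethers, as in the well-known C8 bromination of 5,7-di-O-benzyl flavan-3-ols with NBS.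

Step 11
Reactants: 9 (2R,3S,4S)-7-(benzyloxy)-2-[4-(benzyloxy)phenyl]-3,4-epoxychromane; 17 (2S,3R)-2-[4-(benzyloxy)phenyl]-8-iodo-5,7-bis[(4-methoxybenzyl)oxy]chroman-3-ol
Product: 18 (2R,3S,4S)-7-(benzyloxy)-2-[4-(benzyloxy)phenyl]-4-{(2S,3R)-2-[4-(benzyloxy)phenyl]-3-hydroxy-5,7-bis[(4-methoxybenzyl)oxy]chroman-8-yl}chroman-3-ol
Conditions: 9 (1.5 equiv), NiCl2(dme) (10 mol %), dtbbpy (12 mol %), Cp2TiCl2 (20 mol %), Mn powder (3 equiv), Et3N·HCl (1.5 equiv), DMPU, rt
Reagents that add atoms: none
Why: Proposed new method: Cp2TiCl (trivalent titanium, made from Cp2TiCl2 and Mn) opens the strained benzylic C4–O bond of 9 homolytically (any chlorohydrin formed from this labile epoxide and Et3N·HCl feeds the same radical by halogen abstraction at nickel), the planar C4 radical is captured by the aryl nickel species formed by oxidative addition of 17 to zerovalent nickel on the face anti to the bulky 3-O-titanium group, and reductive elimination from trivalent nickel gives the C4–C8 bond 3,4-trans (4S) with C2 and C3 untouched and the 3-OH released by Et3N·HCl; the closest known reaction type is the Ni/Ti co-catalysed cross-electrophile coupling of epoxides with aryl halides (trans-2-arylcycloalkanols from cycloalkene oxides, benzylic arylation of styrene oxides), and what is new is the chromene oxide and an electron-rich aryl iodide with two ortho oxygens.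

Step 12
Reactants: 18 protected dimer
Product: 19 target
Conditions: H2 (1 atm), Pd(OH)2/C, THF/MeOH/H2O, rt
Reagents that add atoms: none
Why: Heterogeneous hydrogenolysis cleaves the five ArO–CH2Ar bonds (three Bn, two PMB); the C2–O1 bonds, the C4 methine and the interflavan bond survive these neutral conditions, as they do in benzylated proanthocyanidins, so no stereocentre is touched.

**Compound list**
1 | 4-iodophenol | Oc1ccc(I)cc1 | starting material
2 | 1-(benzyloxy)-4-iodobenzene | Ic1ccc(OCc2ccccc2)cc1 | intermediate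
3 | acrolein | C=CC=O | starting material
4 | (E)-3-[4-(benzyloxy)phenyl]prop-2-enal | O=C/C=C/c1ccc(OCc2ccccc2)cc1 | intermediate
5 | resorcinol | Oc1cccc(O)c1 | starting material
6 | 3-(benzyloxy)phenol | Oc1cccc(OCc2ccccc2)c1 | intermediate
7 | titanium tetrakis(3-benzyloxyphenoxide), not isolated | [Ti](Oc1cccc(OCc2ccccc2)c1)(Oc1cccc(OCc2ccccc2)c1)(Oc1cccc(OCc2ccccc2)c1)Oc1cccc(OCc2ccccc2)c1 | intermediate
8 | rac-7-(benzyloxy)-2-[4-(benzyloxy)phenyl]-2H-chromene (racemic, no stereo label) | C(c1ccccc1)Oc1ccc(C2Oc3cc(OCc4ccccc4)ccc3C=C2)cc1 | intermediate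
9 | (2R,3S,4S)-7-(benzyloxy)-2-[4-(benzyloxy)phenyl]-3,4-epoxychromane (epoxide trans to the 2-aryl group) | C(c1ccccc1)Oc1ccc([C@H]2Oc3cc(OCc5ccccc5)ccc3[C@@H]4O[C@H]24)cc1 | intermediate
10 | 1,3-bis[(4-methoxybenzyl)oxy]benzene | COc1ccc(COc2cccc(OCc3ccc(OC)cc3)c2)cc1 | intermediate
11 | 2-{3,5-bis[(4-methoxybenzyl)oxy]phenyl}-4,4,5,5-tetramethyl-1,3,2-dioxaborolane, not isolated | COc1ccc(COc2cc(OCc3ccc(OC)cc3)cc(B3OC(C)(C)C(C)(C)O3)c2)cc1 | intermediate
12 | 3,5-bis[(4-methoxybenzyl)oxy]phenol | COc1ccc(COc2cc(O)cc(OCc3ccc(OC)cc3)c2)cc1 | intermediate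
13 | titanium tetrakis{3,5-bis[(4-methoxybenzyl)oxy]phenoxide}, not isolated | [Ti](Oc1cc(OCc2ccc(OC)cc2)cc(OCc2ccc(OC)cc2)c1)(Oc1cc(OCc2ccc(OC)cc2)cc(OCc2ccc(OC)cc2)c1)(Oc1cc(OCc2ccc(OC)cc2)cc(OCc2ccc(OC)cc2)c1)Oc1cc(OCc2ccc(OC)cc2)cc(OCc2ccc(OC)cc2)c1 | intermediate
14 | rac-2-[4-(benzyloxy)phenyl]-5,7-bis[(4-methoxybenzyl)oxy]-2H-chromene (racemic, no stereo label) | c1c(OCc5ccc(OC)cc5)cc(OCc5ccc(OC)cc5)c2c1OC(c1ccc(OCc5ccccc5)cc1)C=C2 | intermediate
15 | (2R,3R)-2-[4-(benzyloxy)phenyl]-5,7-bis[(4-methoxybenzyl)oxy]-3-(4,4,5,5-tetramethyl-1,3,2-dioxaborolan-2-yl)chromane (2,3-trans), not isolated | c1c(OCc5ccc(OC)cc5)cc(OCc5ccc(OC)cc5)c2c1O[C@@H](c1ccc(OCc5ccccc5)cc1)[C@H](B3OC(C)(C)C(C)(C)O3)C2 | intermediate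
16 | (2S,3R)-2-[4-(benzyloxy)phenyl]-5,7-bis[(4-methoxybenzyl)oxy]chroman-3-ol | c1c(OCc5ccc(OC)cc5)cc(OCc5ccc(OC)cc5)c2c1O[C@@H](c1ccc(OCc5ccccc5)cc1)[C@H](O)C2 | intermediate
17 | (2S,3R)-2-[4-(benzyloxy)phenyl]-8-iodo-5,7-bis[(4-methoxybenzyl)oxy]chroman-3-ol | Ic1c(OCc5ccc(OC)cc5)cc(OCc5ccc(OC)cc5)c2c1O[C@@H](c1ccc(OCc5ccccc5)cc1)[C@H](O)C2 | intermediate
18 | (2R,3S,4S)-7-(benzyloxy)-2-[4-(benzyloxy)phenyl]-4-{(2S,3R)-2-[4-(benzyloxy)phenyl]-3-hydroxy-5,7-bis[(4-methoxybenzyl)oxy]chroman-8-yl}chroman-3-ol | C(c1ccccc1)Oc1ccc([C@H]2Oc3cc(OCc5ccccc5)ccc3[C@@H](c3c(OCc5ccc(OC)cc5)cc(OCc5ccc(OC)cc5)c4c3O[C@@H](c3ccc(OCc5ccccc5)cc3)[C@H](O)C4)[C@@H]2O)cc1 | intermediate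
19 | (2R,3S,4S)-2-(4-hydroxyphenyl)-4-[(2S,3R)-3,5,7-trihydroxy-2-(4-hydroxyphenyl)chroman-8-yl]chromane-3,7-diol | Oc1ccc([C@H]2Oc3cc(O)ccc3[C@@H](c3c(O)cc(O)c4c3O[C@@H](c3ccc(O)cc3)[C@H](O)C4)[C@@H]2O)cc1 | target

**Totals**
- Total step count: 12.
- Longest linear sequence: 7 steps (5 → 10 → 12 → 14 → 16 → 17 → 18 → 19, steps 6–12). The line from 1 through 2 and 4 into step 8 is equally long.

**Steps most likely to fail**

(a) The coupling of step 11. The iodide 17 is electron-rich and has two ortho oxygens, so oxidative addition and radical capture at nickel may lose against hydrodeiodination of 17, dimerisation of the C4 radical, or deoxygenation of 9 back to the chromene. The fallback gives up the radical and forms the bond through the cation. It sets out from epoxide 9 and the non-iodinated flavan-3-ol 16 (3 equiv), with BF3·OEt2 (0.2 equiv) in CH2Cl2 at −78 °C. The epoxide ionises to the para-alkoxybenzylic C4 cation, and C8 of ring D attacks anti to the 3-oxygen. The route is rejoined at 18, step 10 is skipped, and no new compound is made.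

(b) The resolving epoxidation of step 5. The selectivity factor may be modest, and the para-alkoxybenzylic epoxide may not survive the peracid medium. The fallback moves the resolution to the dimer stage.
- It sets out from racemic 8, which is epoxidised with dimethyldioxirane in acetone/CH2Cl2 at −40 °C. These conditions are neutral and the reagent attacks anti to the 2-aryl group.
- This gives the racemic trans epoxide F1, which is freed of volatiles only and coupled with enantiopure 17 under the conditions of step 11.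
- The lower unit then acts as an internal resolving agent. Compound 18 and the diastereomeric dimer F2 (upper unit 2S,3R,4R) are separated by chromatography, and the route is rejoined at 18.

(c) The borylative resolution of step 9. The 5-alkoxy group crowds C4, and the very electron-rich styrene unit may add Cu–Bpin slowly or with poor discrimination. The fallback replaces catalytic resolution by a classical one.
- It sets out from racemic 14. BH3·THF followed by H2O2/aq NaOH adds anti to the 2-aryl group with boron at C3 and gives the racemic trans flavan-3-ol F3.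
- Esterification with (S)-O-methylmandelic acid (DCC, DMAP, CH2Cl2) gives the mandelate of the (2S,3R) alcohol F4 and the mandelate of the (2R,3S) alcohol F5.
- These are separated by chromatography or crystallisation. LiOH in THF/H2O cleaves F4, and the route is rejoined at 16.

**Further compounds**
F0 | step 11 | none | none
F1 | step 5 | racemic trans epoxide (9 plus its mirror image) | C(c1ccccc1)Oc1ccc([C@H]2Oc3cc(OCc5ccccc5)ccc3[C@@H]4O[C@H]24)cc1.C(c1ccccc1)Oc1ccc([C@@H]2Oc3cc(OCc5ccccc5)ccc3[C@H]4O[C@@H]24)cc1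
F2 | step 5 | diastereomeric dimer, upper unit 2S,3R,4R, lower unit 2S,3R | C(c1ccccc1)Oc1ccc([C@@H]2Oc3cc(OCc5ccccc5)ccc3[C@H](c3c(OCc5ccc(OC)cc5)cc(OCc5ccc(OC)cc5)c4c3O[C@@H](c3ccc(OCc5ccccc5)cc3)[C@H](O)C4)[C@H]2O)cc1
F3 | step 9 | racemic trans flavan-3-ol (16 plus its mirror image) | c1c(OCc5ccc(OC)cc5)cc(OCc5ccc(OC)cc5)c2c1O[C@@H](c1ccc(OCc5ccccc5)cc1)[C@H](O)C2.c1c(OCc5ccc(OC)cc5)cc(OCc5ccc(OC)cc5)c2c1O[C@H](c1ccc(OCc5ccccc5)cc1)[C@@H](O)C2
F4 | step 9 | (S)-O-methylmandelate of the (2S,3R) alcohol | c1c(OCc5ccc(OC)cc5)cc(OCc5ccc(OC)cc5)c2c1O[C@@H](c1ccc(OCc5ccccc5)cc1)[C@H](OC(=O)[C@@H](OC)c1ccccc1)C2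
F5 | step 9 | (S)-O-methylmandelate of the (2R,3S) alcohol | c1c(OCc5ccc(OC)cc5)cc(OCc5ccc(OC)cc5)c2c1O[C@H](c1ccc(OCc5ccccc5)cc1)[C@@H](OC(=O)[C@@H](OC)c1ccccc1)C2
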